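| setting | elm | maple | larch | cedar |
|---|---|---|---|---|
| substrate | 0.400 M | 0.200 M | 0.400 M | 0.130 M |
| partner | 0.320 M | 0.120 M | 0.320 M | 0.960 M |
| product |  |  | 0.200 M |  |
| time |  |  |  | 16 h |

- elm run (time / h: [product] / M): 2.0: 0.0780; 4.0: 0.1159; 6.0: 0.1398; 8.0: 0.1523; 10: 0.1587; 12: 0.1628; 14: 0.1676; 16: 0.1680
- maple run (time / h: [product] / M): 2.0: 0.0172; 4.0: 0.0268; 6.0: 0.0338; 8.0: 0.0381; 10: 0.0414; 12: 0.0437; 14: 0.0434; 16: 0.0453
- larch run (time / h: [product] / M): 2.0: 0.2770; 4.0: 0.3156; 6.0: 0.3376; 8.0: 0.3527; 10: 0.3570; 12: 0.3615; 14: 0.3657; 16: 0.3668

(standard deviation of a reading: 0.001 M)

- product in the cedar run at 16 h, as a share of the substrate charged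
- which of these the readings show (the product binds the substrate / the second partner is lost in pairs / nothing beyond the main steps / the product binds the second partner / the second partner is lost by itself)

- Overall: substrate + partner -> product.
- Constant volume, constant temperature.
- "The second partner" is partner.

The slowness of the last hours of the elm run was my way in. From 12 h to 16 h its readings rose by 0.00520 M, less than the 0.0780 M of its first 2.0 h, yet the partner charged, less the product made, stood at 0.152 M on paper. So I supposed that partner, the limiting reagent in elm, was also lost by itself. Larch, charged with 0.200 M of product, gained 0.0770 M in its first 2.0 h, close to the 0.0780 M of elm, and I set product aside.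

Let product form at k·S·B and partner vanish at m·B, with S and B the substrate and partner concentrations. Then partner used = product + a·L, where a is m/k and L is the natural log of substrate charged over substrate left.

Counting zero partner at 16 h, elm gave 0.279 M and maple, a different charge, gave 0.291 M. They parted, and I suspected the zero. L grows at k·B, so the first elm reading, with L = 0.217 and partner reckoned at 0.181 M by then, gave k = 0.433 M⁻¹ h⁻¹ from the mean of that partner and the charge. From this I roughly reckoned partner left at 16 h: 0.009314 M in elm and 0.005964 M in maple. Corrected, the two ways read 0.262 M and 0.268 M, closer than before. I kept their mean, 0.265 M, as the break-even level: the substrate concentration at which partner goes equally to product and to loss.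

For cedar I let substrate take its share of partner at once and the rest decay. That gave L = 2.63, or 1.14 powers of ten, so my figure was 92.8%.

The forecast said 93% and the second partner is lost by itself, on these grounds: “Both elm and maple stall with substrate and partner apparently left, so partner is being lost.”

The cedar run gave 93.3%, and the readings showed that the second partner is lost by itself. A fit in which the product binds the second partner stayed 18 scatter widths from them.

    substrate + partner → product (0.4392 M⁻¹ h⁻¹)
    partner → lost reagent (0.1163 h⁻¹)

At that yield L is 2.71, so the break-even level puts cedar's partner lost by itself at 0.718 M, beside 0.121 M of product from 0.960 M charged. In larch the gain of 0.167 M carries a loss of 0.143 M, together 0.310 M of the 0.320 M charged.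

(The runs stem from a simulated flask for substances that don't exist, noise included.)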